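Follow one molecule of partner through its forks before integrating anything.

| flask | substrate | partner | scavenger | time |
|---|---|---|---|---|
| theta | 0.050 M | 1.10 equiv | 0.800 equiv | 10 h |
| epsilon | 0.050 M | 1.10 equiv | 0.800 equiv | 20 h |
| gamma | 0.050 M | 1.10 equiv | 0.800 equiv | 40 h |

    substrate + partner → first product + released group (k1 = 11 M⁻¹ h⁻¹)
    partner + first product → double product + released group (k2 = 32 M⁻¹ h⁻¹)
    2 partner → homo dimer (k3 = 4.7 M⁻¹ h⁻¹)
    substrate + released group ⇌ idle adduct, settled at all times (K4 = 45 M⁻¹)
    scavenger + released group → scavenged by-product (k5 = 280 M⁻¹ h⁻¹)

- amounts and yields of released group count idle adduct too
- where a step has two of a species, its rate is k times that concentration squared, and two are used at each turn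
- run time (theta): 10 h

1. which of these there is most of at the end, counted by the substrate in it, theta (first product / double product / substrate)
2. which of these there is most of at the end, counted by the substrate in it, epsilon (first product / double product / substrate)
3. which of these there is most of at the end, counted by the substrate in it, gamma (first product / double product / substrate)
4. the largest of these amounts at the end, in percent of the substrate charged, theta
5. the largest of these amounts at the end, in percent of the substrate charged, epsilon
6. the largest of these amounts at the end, in percent of the substrate charged, gamma

A free partner either couples or meets another partner. We therefore reckon on exposure, the time integral of c(partner). Coupling consumes free substrate and not idle adduct, but as an approximation we count the two together and let their sum fall exponentially in exposure with constant 11 M⁻¹ h⁻¹, so the bounds below are bounds within that approximation. In this reckoning the sum stops falling when exposure stops growing. At the start, loss to homo dimer against loss to coupling gives the fork ratio, 0.940. Partner's first half-life by dimerisation alone, 1.93 h, is shorter than the run times, so we expect exposure to be complete, and one answer, in theta, epsilon and gamma.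

Holding coupling demand constant, the substrate fraction left is one plus the fork ratio, raised to minus 1.17. First product couples faster than substrate, so taking the demand at its starting value lets partner last longest and gives the lower bound, 46.0%. Taking the demand as if each substrate-derived molecule coupled at 32 M⁻¹ h⁻¹ spends partner soonest and gives the upper bound, 72.1%.

To tighten this, we evaluate demand at mid-exposure of the lower-bound case, where it is 1.22 times the starting value, so the fork ratio becomes 0.771. We commit to substrate at 51.2% in theta, 51.2% in epsilon and 51.2% in gamma. The same exposure leaves first product at 19.4% and double product at 29.4%. The largest is therefore substrate in theta, substrate in epsilon and substrate in gamma.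

The forecast names substrate, substrate and substrate for theta, epsilon and gamma, at 51%, 51% and 51%, which lies inside our bracket . On the adduct it says: “Adduct slowly returns free substrate, and I counted it as substrate.”

The flasks give substrate at 50.0% in theta, substrate at 50.6% in epsilon and substrate at 50.9% in gamma. Theta ends with 0.163% of its partner charge free. A neighbour of gamma with 4.40 equiv of partner has a fork ratio of 3.76, and the constant-demand expression gives 16.1% substrate, adduct included. After 40.0 h, that neighbour holds substrate 7.21% and idle adduct 11.2%, together 18.4%.

The constants used here come from no measurement; the result is computed.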